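**Retrosynthetic overview**
1. Target 17 ⇐ 14: the sulfate is carried as a 2,2,2-trichloroethyl diester and unveiled last, together with three acetates.
2. 14 ⇐ 13 by a proposed enantioselective proton-initiated bicyclisation of a (2Z,6E)-farnesyl arene. Ring A, then ring B, the trans ring fusion (C5, C10), C9 (CH2Ar axial, dictated by the Z olefin) and the C7=C8 olefin are formed in this one step.
3. 13 ⇐ 9 by protecting-group exchange; 9 ⇐ aryllithium 8 + (2Z,6E)-farnesyl bromide 7 (C11–aryl bond).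
4. Arene 5 ⇐ 2,4,5-trihydroxybenzaldehyde 1 (MOM, Dakin, silyl), which singles out the oxygen that becomes the sulfate. The aromatic ring is bought; rings A and B are made last.

Assumption: 1, (2Z,6E)-farnesol 6 and 2,2,2-trichloroethyl chlorosulfate are bought as pure compounds; the decalin is numbered as a drimane (C5, C9, C10 stereocentres, C11 = benzylic CH2; target = 5S,9R,10S, CH2Ar trans to the angular methyl); the (S,S) acid of step 9 is taken to give this series, and its (R,R) antipode is used if the first run shows the opposite sense; "(2Z,6E)-farnesyl" = (2Z,6E)-3,7,11-trimethyldodeca-2,6,10-trien-1-yl.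

**Route**

Step 1
Reactants: 1 2,4,5-trihydroxybenzaldehyde
Product: 2 2,4,5-tris(methoxymethoxy)benzaldehyde
Conditions: NaH (3.3 equiv), MeOCH2Cl (3.6 equiv), DMF, 0 °C → rt
Reagents that add atoms: chloromethyl methyl ether, COCCl
Why: Williamson O-alkylation of all three phenoxides (NaH also breaks the chelate of the 2-OH); no stereocentre is involved.

Step 2
Reactants: 2 2,4,5-tris(methoxymethoxy)benzaldehyde
Product: 4 2,4,5-tris(methoxymethoxy)phenol, via aryl formate 3 (not isolated)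
Conditions: mCPBA (1.3 equiv), CH2Cl2, 0 °C → rt; then K2CO3 (0.1 equiv), MeOH, rt
Reagents that add atoms: 3-chloroperbenzoic acid, O=C(OO)c1cccc(Cl)c1
Why: Dakin-type Baeyer–Villiger oxidation in which the electron-rich aryl group migrates, followed by methanolysis of the formate.

Step 3
Reactants: 4 2,4,5-tris(methoxymethoxy)phenol
Product: 5 triisopropyl[2,4,5-tris(methoxymethoxy)phenoxy]silane
Conditions: i-Pr3SiCl, imidazole, DMF, rt
Reagents that add atoms: chlorotri(propan-2-yl)silane, CC(C)[Si](Cl)(C(C)C)C(C)C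
Why: Standard silylation; the bulky silyl ether marks the future sulfate oxygen and does not direct lithiation.

Step 4
Reactants: 6 (2Z,6E)-farnesol
Product: 7 (2Z,6E)-farnesyl bromide
Conditions: PBr3 (0.4 equiv), Et2O, −10 °C, 30 min; used crude at once
Reagents that add atoms: phosphorus tribromide, BrP(Br)Br
Why: SN2 displacement of the phosphite ester by bromide at the primary allylic carbon at low temperature, which keeps the 2Z geometry.

Step 5
Reactants: 5 triisopropyl[2,4,5-tris(methoxymethoxy)phenoxy]silane; 7 (2Z,6E)-farnesyl bromide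
Product: 9 triisopropyl{2,4,5-tris(methoxymethoxy)-3-[(2Z,6E)-farnesyl]phenoxy}silane, via aryllithium 8 (not isolated)
Conditions: n-BuLi, Me2NCH2CH2NMe2, THF, 0 °C; CuBr·SMe2 (10 mol %), then 7, −78 → 0 °C
Reagents that add atoms: none
Why: Directed ortho-metalation at the only C–H flanked by two MOM ethers, then copper-catalysed SN2 allylation at the primary carbon, which forms the C11–aryl bond without touching the Z olefin.

Step 6
Reactants: 9 triisopropyl{2,4,5-tris(methoxymethoxy)-3-[(2Z,6E)-farnesyl]phenoxy}silane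
Product: 10 2,4,5-tris(methoxymethoxy)-3-[(2Z,6E)-farnesyl]phenol
Conditions: Bu4NF, AcOH (1:1), THF, 0 °C
Reagents that add atoms: none
Why: Fluoride-mediated desilylation of the aryl silyl ether; the acetic acid buffer keeps the electron-rich phenol from being oxidised as its phenoxide.

Step 7
Reactants: 10 2,4,5-tris(methoxymethoxy)-3-[(2Z,6E)-farnesyl]phenol
Product: 11 2,4,5-tris(methoxymethoxy)-3-[(2Z,6E)-farnesyl]phenyl 2,2,2-trichloroethyl sulfate
Conditions: Cl3CCH2OSO2Cl, Et3N, 4-(dimethylamino)pyridine (cat.), THF, 0 °C → rt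
Reagents that add atoms: 2,2,2-trichloroethyl chlorosulfate, ClS(=O)(=O)OCC(Cl)(Cl)Cl
Why: Sulfuryl transfer to the single free phenol fixes the sulfate position while both neighbours are inert MOM ethers, and gives an acid-stable sulfate diester.

Step 8
Reactants: 11 2,4,5-tris(methoxymethoxy)-3-[(2Z,6E)-farnesyl]phenyl 2,2,2-trichloroethyl sulfate
Product: 13 2,4,5-triacetoxy-3-[(2Z,6E)-farnesyl]phenyl 2,2,2-trichloroethyl sulfate, via triol 12 (not isolated)
Conditions: 0.5 M HCl in degassed MeOH/THF, rt; evaporate; Ac2O, pyridine, 4-(dimethylamino)pyridine (cat.), 0 °C → rt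
Reagents that add atoms: acetic anhydride, CC(=O)OC(C)=O
Why: Acid-catalysed acetal exchange removes the MOM groups under conditions that spare trisubstituted olefins and the sulfate diester, and acetylation then makes the two oxygens next to the side chain non-nucleophilic for step 9.

Step 9
Reactants: 13 2,4,5-triacetoxy-3-[(2Z,6E)-farnesyl]phenyl 2,2,2-trichloroethyl sulfate
Product: 14 2,4,5-triacetoxy-3-{[(1R,4aS,8aS)-2,5,5,8a-tetramethyl-1,4,4a,5,6,7,8,8a-octahydronaphthalen-1-yl]methyl}phenyl 2,2,2-trichloroethyl sulfate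
Conditions: (S,S)-IDPi acid HN[P(=NSO2CF3)(O2C20H10Ar2)]2, Ar = 3,5-(t-Bu)2C6H3 (5 mol %), (CF3)3COH/CH2Cl2 3:1, −30 → 0 °C
Reagents that add atoms: none
Why: Proposed new method: the confined chiral Brønsted acid protonates the terminal olefin of the farnesyl chain inside its pocket and the chain closes through a chair–chair transition state, anti addition across the 6E olefin giving the trans fusion (10-Me and 5-H anti, both S) while the 2Z olefin must carry its CH2Ar group axial, so C9 forms with CH2Ar anti to the angular methyl (9R); in the resulting C8 cation the axial 7-H is aligned with the empty orbital but 9-H is equatorial and lies in its nodal plane, so the catalyst anion removes 7-H to give the C7=C8 olefin without scrambling C9 (any exocyclic isomer is re-protonated to the same cation and drained to the ring olefin on warming), and the acetate and sulfate diester oxygens are too electron-poor to trap the cation; the closest known reaction type is the enantioselective proton-initiated polyene cyclisation of 2E-configured polyprenyl alcohols, phenols and arenes by IDPi acids or Lewis acid-assisted chiral Brønsted acids, which ends by O- or aryl-capture and has not been shown for a 2Z-farnesyl arene with olefin-forming termination.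

Step 10
Reactants: 14 2,4,5-triacetoxy-3-{[(1R,4aS,8aS)-2,5,5,8a-tetramethyl-1,4,4a,5,6,7,8,8a-octahydronaphthalen-1-yl]methyl}phenyl 2,2,2-trichloroethyl sulfate
Product: 17 2,4,5-trihydroxy-3-{[(1R,4aS,8aS)-2,5,5,8a-tetramethyl-1,4,4a,5,6,7,8,8a-octahydronaphthalen-1-yl]methyl}phenyl hydrogen sulfate, via ammonium sulfate triacetate 15 (not isolated), via ammonium salt of the target 16 (not isolated)
Conditions: Zn dust, HCO2NH4, MeOH, rt; filter; 7 M NH3 in MeOH, 0 °C → rt, argon; cold 0.1 M HCl to pH 2, n-BuOH extraction, lyophilise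
Reagents that add atoms: none
Why: Zinc-mediated reductive β-elimination frees the sulfate monoester first, so that the ammonolysis of the three aryl acetates never places a free phenoxide next to a sulfate diester; neither operation touches the olefin or the three stereocentres.

**Compound list**
1 | 2,4,5-trihydroxybenzaldehyde | O=Cc1cc(O)c(O)cc1O | starting material
2 | 2,4,5-tris(methoxymethoxy)benzaldehyde | O=Cc1cc(OCOC)c(OCOC)cc1OCOC | intermediate
3 | 2,4,5-tris(methoxymethoxy)phenyl formate | O=COc1cc(OCOC)c(OCOC)cc1OCOC | intermediate (not isolated)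
4 | 2,4,5-tris(methoxymethoxy)phenol | Oc1cc(OCOC)c(OCOC)cc1OCOC | intermediate
5 | triisopropyl[2,4,5-tris(methoxymethoxy)phenoxy]silane | CC(C)[Si](Oc1cc(OCOC)c(OCOC)cc1OCOC)(C(C)C)C(C)C | intermediate
6 | (2Z,6E)-farnesol, (2Z,6E)-3,7,11-trimethyldodeca-2,6,10-trien-1-ol | CC(C)=CCC/C(C)=C/CC/C(C)=C\CO | starting material
7 | (2Z,6E)-farnesyl bromide, (2Z,6E)-1-bromo-3,7,11-trimethyldodeca-2,6,10-triene | CC(C)=CCC/C(C)=C/CC/C(C)=C\CBr | intermediate
8 | [2,3,6-tris(methoxymethoxy)-5-(triisopropylsilyloxy)phenyl]lithium | [Li]c1c(OCOC)c(OCOC)cc(O[Si](C(C)C)(C(C)C)C(C)C)c1OCOC | intermediate (not isolated)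
9 | triisopropyl{2,4,5-tris(methoxymethoxy)-3-[(2Z,6E)-3,7,11-trimethyldodeca-2,6,10-trien-1-yl]phenoxy}silane | CC(C)=CCC/C(C)=C/CC/C(C)=C\Cc1c(OCOC)c(OCOC)cc(O[Si](C(C)C)(C(C)C)C(C)C)c1OCOC | intermediate
10 | 2,4,5-tris(methoxymethoxy)-3-[(2Z,6E)-3,7,11-trimethyldodeca-2,6,10-trien-1-yl]phenol | CC(C)=CCC/C(C)=C/CC/C(C)=C\Cc1c(OCOC)c(OCOC)cc(O)c1OCOC | intermediate
11 | 2,4,5-tris(methoxymethoxy)-3-[(2Z,6E)-3,7,11-trimethyldodeca-2,6,10-trien-1-yl]phenyl 2,2,2-trichloroethyl sulfate | CC(C)=CCC/C(C)=C/CC/C(C)=C\Cc1c(OCOC)c(OCOC)cc(OS(=O)(=O)OCC(Cl)(Cl)Cl)c1OCOC | intermediate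
12 | 2,4,5-trihydroxy-3-[(2Z,6E)-3,7,11-trimethyldodeca-2,6,10-trien-1-yl]phenyl 2,2,2-trichloroethyl sulfate | CC(C)=CCC/C(C)=C/CC/C(C)=C\Cc1c(O)c(O)cc(OS(=O)(=O)OCC(Cl)(Cl)Cl)c1O | intermediate (not isolated)
13 | 2,4,5-triacetoxy-3-[(2Z,6E)-3,7,11-trimethyldodeca-2,6,10-trien-1-yl]phenyl 2,2,2-trichloroethyl sulfate | CC(C)=CCC/C(C)=C/CC/C(C)=C\Cc1c(OC(C)=O)c(OC(C)=O)cc(OS(=O)(=O)OCC(Cl)(Cl)Cl)c1OC(C)=O | intermediate
14 | 2,4,5-triacetoxy-3-{[(1R,4aS,8aS)-2,5,5,8a-tetramethyl-1,4,4a,5,6,7,8,8a-octahydronaphthalen-1-yl]methyl}phenyl 2,2,2-trichloroethyl sulfate | CC1=CC[C@H]2C(C)(C)CCC[C@]2(C)[C@@H]1Cc1c(OC(C)=O)c(OC(C)=O)cc(OS(=O)(=O)OCC(Cl)(Cl)Cl)c1OC(C)=O | intermediate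
15 | ammonium 2,4,5-triacetoxy-3-{[(1R,4aS,8aS)-2,5,5,8a-tetramethyl-1,4,4a,5,6,7,8,8a-octahydronaphthalen-1-yl]methyl}phenyl sulfate | CC1=CC[C@H]2C(C)(C)CCC[C@]2(C)[C@@H]1Cc1c(OC(C)=O)c(OC(C)=O)cc(OS(=O)(=O)[O-])c1OC(C)=O.[NH4+] | intermediate (not isolated)
16 | ammonium 2,4,5-trihydroxy-3-{[(1R,4aS,8aS)-2,5,5,8a-tetramethyl-1,4,4a,5,6,7,8,8a-octahydronaphthalen-1-yl]methyl}phenyl sulfate | CC1=CC[C@H]2C(C)(C)CCC[C@]2(C)[C@@H]1Cc1c(O)c(O)cc(OS(=O)(=O)[O-])c1O.[NH4+] | intermediate (not isolated)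
17 | 2,4,5-trihydroxy-3-{[(1R,4aS,8aS)-2,5,5,8a-tetramethyl-1,4,4a,5,6,7,8,8a-octahydronaphthalen-1-yl]methyl}phenyl hydrogen sulfate | CC1=CC[C@H]2C(C)(C)CCC[C@]2(C)[C@@H]1Cc1c(O)c(O)cc(OS(=O)(=O)O)c1O | target

**Step count and risks**

Total step count: 10. Longest linear sequence: 9 (steps 1, 2, 3, 5, 6, 7, 8, 9, 10).

Steps most likely to fail:

Step 9 (the proposed new cyclisation). Enantio-induction, complete bicyclisation and the position of the olefin are all unproven. The fallback uses known chemistry, sets out from 13 and comes back at 14. Compound 13 is cyclised with an achiral superacid (ClSO3H, 2-nitropropane, −78 °C), the established way to convert farnesyl arenes into bicyclic drimenyl arenes through the same chair–chair fold. This gives 14 as a racemate, that is together with its mirror image 2,4,5-triacetoxy-3-{[(1S,4aR,8aR)-2,5,5,8a-tetramethyl-1,4,4a,5,6,7,8,8a-octahydronaphthalen-1-yl]methyl}phenyl 2,2,2-trichloroethyl sulfate F1. Olefin isomers are removed on AgNO3-impregnated silica, the enantiomers are separated by preparative HPLC on an amylose tris(3,5-dimethylphenylcarbamate) phase, F1 is discarded and 14 goes on to step 10.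

Step 8 (acidic MOM cleavage on the polyene). Risks are chroman formation from the ortho-hydroxy farnesyl arene, air oxidation of triol 12, and attack of the neighbouring phenol on the sulfate diester during acetylation (the reason Ac2O is kept in excess with pyridine as the only base). The fallback sets out from 11 and comes back at 12. Me3SiOSO2CF3 and 2,2′-bipyridyl in CH2Cl2 at 0 °C convert the three aryl MOM ethers directly, without any protic acid, into 3-[(2Z,6E)-farnesyl]-2,4,5-tris(trimethylsilyloxy)phenyl 2,2,2-trichloroethyl sulfate F2. Neutral methanol then solvolyses the silyl ethers to triol 12, which is acetylated at once as in step 8.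

Step 10 (unveiling). The reductive loss of the trichloroethyl group may be incomplete or may cost the electron-rich aryl sulfate. The fallback installs the sulfate last instead, sets out from 9 and comes back at 16. Compound 9 is treated with HCl in MeOH to give 3-[(2Z,6E)-farnesyl]-5-(triisopropylsilyloxy)benzene-1,2,4-triol F3. Acetylation (Ac2O, pyridine) gives 3-[(2Z,6E)-farnesyl]-5-(triisopropylsilyloxy)benzene-1,2,4-triyl triacetate F4. The conditions of step 9 cyclise it to the bicyclic silyl ether triacetate F5. HF·pyridine (THF, 0 °C, kept acidic to suppress acetyl migration) frees the phenol F6. SO3·pyridine in pyridine gives the pyridinium sulfate triacetate F7. 7 M NH3 in MeOH then gives 16, which is acidified to 17 as in step 10.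

Further compounds
F1 | step 9 | 2,4,5-triacetoxy-3-{[(1S,4aR,8aR)-2,5,5,8a-tetramethyl-1,4,4a,5,6,7,8,8a-octahydronaphthalen-1-yl]methyl}phenyl 2,2,2-trichloroethyl sulfate | CC1=CC[C@@H]2C(C)(C)CCC[C@@]2(C)[C@H]1Cc1c(OC(C)=O)c(OC(C)=O)cc(OS(=O)(=O)OCC(Cl)(Cl)Cl)c1OC(C)=O
F2 | step 8 | 3-[(2Z,6E)-3,7,11-trimethyldodeca-2,6,10-trien-1-yl]-2,4,5-tris(trimethylsilyloxy)phenyl 2,2,2-trichloroethyl sulfate | CC(C)=CCC/C(C)=C/CC/C(C)=C\Cc1c(O[Si](C)(C)C)c(O[Si](C)(C)C)cc(OS(=O)(=O)OCC(Cl)(Cl)Cl)c1O[Si](C)(C)C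
F3 | step 10 | 3-[(2Z,6E)-3,7,11-trimethyldodeca-2,6,10-trien-1-yl]-5-(triisopropylsilyloxy)benzene-1,2,4-triol | CC(C)=CCC/C(C)=C/CC/C(C)=C\Cc1c(O)c(O)cc(O[Si](C(C)C)(C(C)C)C(C)C)c1O
F4 | step 10 | 3-[(2Z,6E)-3,7,11-trimethyldodeca-2,6,10-trien-1-yl]-5-(triisopropylsilyloxy)benzene-1,2,4-triyl triacetate | CC(C)=CCC/C(C)=C/CC/C(C)=C\Cc1c(OC(C)=O)c(OC(C)=O)cc(O[Si](C(C)C)(C(C)C)C(C)C)c1OC(C)=O
F5 | step 10 | 3-{[(1R,4aS,8aS)-2,5,5,8a-tetramethyl-1,4,4a,5,6,7,8,8a-octahydronaphthalen-1-yl]methyl}-5-(triisopropylsilyloxy)benzene-1,2,4-triyl triacetate | CC1=CC[C@H]2C(C)(C)CCC[C@]2(C)[C@@H]1Cc1c(OC(C)=O)c(OC(C)=O)cc(O[Si](C(C)C)(C(C)C)C(C)C)c1OC(C)=O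
F6 | step 10 | 5-hydroxy-3-{[(1R,4aS,8aS)-2,5,5,8a-tetramethyl-1,4,4a,5,6,7,8,8a-octahydronaphthalen-1-yl]methyl}benzene-1,2,4-triyl triacetate | CC1=CC[C@H]2C(C)(C)CCC[C@]2(C)[C@@H]1Cc1c(OC(C)=O)c(OC(C)=O)cc(O)c1OC(C)=O
F7 | step 10 | pyridinium 2,4,5-triacetoxy-3-{[(1R,4aS,8aS)-2,5,5,8a-tetramethyl-1,4,4a,5,6,7,8,8a-octahydronaphthalen-1-yl]methyl}phenyl sulfate | CC1=CC[C@H]2C(C)(C)CCC[C@]2(C)[C@@H]1Cc1c(OC(C)=O)c(OC(C)=O)cc(OS(=O)(=O)[O-])c1OC(C)=O.c1cc[nH+]cc1
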